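**Plan**
- **Numbering and cuts.** ent-Kaurane numbering is used: ring A = C1–C5, C10; ring C = C8, C9, C11–C14; C6 on C5; C7 on C8; C15–C17 complete ring D; C18 and C19 on C4; C20 on C10. Retrosynthetic cuts, in order: the O–C16/O–C17 and H–C5/O–C6 bonds (the diol and the C6 aldehyde both go back to exocyclic methylenes), then C8–C15, C7–C8 and C9–C10.
- **Enabling feature.** Quaternary C8 carries the C7 aldehyde. It lies one carbon (C15) from C16, which bears the C17 branch and is bonded to C13. C15–C16(=C17) is therefore a 2-substituted allyl group anchored on C13, 1,3 to C8 across ring C, so an enamine of C7 can be allylated at C8.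
- **Forward order.** Rings A and C start as six-membered rings. They are joined at C9–C10 by a ketal Claisen rearrangement whose chair (C10–C5–C6–O–C8–C9) imitates the absent ring B. C7 is then added to the C8 ketone, and ring D is closed last by palladium.
- **Stereochemistry.** C4 comes from an asymmetric phase-transfer methylation and C13 from a Rh/(R)-BINAP conjugate addition. C10 follows from C4 (bond formation opposite the pseudoaxial ester). C9 follows from the chair and from ketone equilibration (trans to C13). C8 is set by the one-carbon tether, C16 by exo-face osmylation, and C5 by hydroboration opposite axial C19 and C20.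

Key step: step 13

Assumption: the target is handled as the open 6-oxo 19-acid that is drawn; reversible closure to a 19,6-lactol would not change the route.

Step 1
Reactants: 1 tert-butyl 2-oxocyclohexane-1-carboxylate
Product: 2 tert-butyl (1R)-1-methyl-2-oxocyclohexane-1-carboxylate
Conditions: MeI, CsOH·H2O, C2-symmetric N-spiro bis(binaphthyl)ammonium bromide (1 mol %, the antipode that gives R), toluene, −40 °C
Reagents that add atoms: iodomethane, CI
Why: Asymmetric phase-transfer C-alkylation of a cyclic β-keto ester, in which the chiral ammonium enolate ion pair exposes one face to MeI and so sets quaternary C4 with C18 and C19 in place.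

Step 2
Reactants: 2 tert-butyl (1R)-1-methyl-2-oxocyclohexane-1-carboxylate
Product: 3 tert-butyl (1R)-1,3-dimethyl-2-oxocyclohexane-1-carboxylate (C3 epimers)
Conditions: LiN(iPr)2, THF, −78 °C; MeI, −78 → 0 °C
Reagents that add atoms: iodomethane, CI
Why: Kinetic enolate alkylation that can occur only on the C10 side because C4 is quaternary; it brings in C20, and the new centre is erased in the next step.

Step 3
Reactants: 3 tert-butyl (1R)-1,3-dimethyl-2-oxocyclohexane-1-carboxylate (C3 epimers)
Product: 4 tert-butyl (1R)-1,3-dimethyl-2-(trifluoromethylsulfonyloxy)cyclohex-2-ene-1-carboxylate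
Conditions: KN(SiMe3)2, THF, 0 °C; PhNTf2, 0 °C → rt
Reagents that add atoms: N-phenylbis(trifluoromethanesulfonimide), O=S(=O)(N(c1ccccc1)S(=O)(=O)C(F)(F)F)C(F)(F)F
Why: Enol triflate formation from the only possible (tetrasubstituted) enolate, as practised on 2,2,6-trisubstituted cyclohexanones, fixes the C5=C10 double bond.

Step 4
Reactants: 4 tert-butyl (1R)-1,3-dimethyl-2-(trifluoromethylsulfonyloxy)cyclohex-2-ene-1-carboxylate
Product: 5 tert-butyl (1R)-2-(hydroxymethyl)-1,3-dimethylcyclohex-2-ene-1-carboxylate
Conditions: Bu3SnCH2OH, Pd(PPh3)4 (5 mol %), LiCl (3 equiv), dioxane, 100 °C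
Reagents that add atoms: (tributylstannyl)methanol, CCCC[Sn](CCCC)(CCCC)CO
Why: Stille coupling of a vinyl triflate with a hydroxymethylstannane installs C6 as the primary allylic alcohol needed for the sigmatropic union, and the bulky tert-butyl ester resists lactonisation.

Step 5
Reactants: 6 cyclohex-2-en-1-one; 7 4,4,5,5-tetramethyl-2-(prop-1-en-2-yl)-1,3,2-dioxaborolane
Product: 8 (3R)-3-(prop-1-en-2-yl)cyclohexan-1-one
Conditions: [Rh(OH)(cod)]2 (1.5 mol %), (R)-BINAP (3.3 mol %), dioxane/H2O 10:1, 50 °C
Reagents that add atoms: none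
Why: Hayashi–Miyaura asymmetric 1,4-addition of an alkenylboron reagent, where (R)-BINAP on rhodium selects the enone face that gives R at C13; the oxygen-free isopropenyl group avoids β-oxygen elimination from the alkenylrhodium species.

Step 6
Reactants: 8 (3R)-3-(prop-1-en-2-yl)cyclohexan-1-one
Product: 9 (3R)-1,1-dimethoxy-3-(prop-1-en-2-yl)cyclohexane
Conditions: HC(OMe)3, p-TsOH (1 mol %), MeOH, rt
Reagents that add atoms: trimethyl orthoformate, COC(OC)OC
Why: Acid-catalysed ketalisation driven by the orthoformate prepares C8 for exchange with the allylic alcohol.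

Step 7
Reactants: 5 tert-butyl (1R)-2-(hydroxymethyl)-1,3-dimethylcyclohex-2-ene-1-carboxylate; 9 (3R)-1,1-dimethoxy-3-(prop-1-en-2-yl)cyclohexane
Product: 11 tert-butyl (1R,3S)-1,3-dimethyl-2-methylidene-3-[(1S,4R)-2-oxo-4-(prop-1-en-2-yl)cyclohexyl]cyclohexane-1-carboxylate, via allyl vinyl ether 10 (not isolated)
Conditions: EtCO2H (10 mol %), xylenes, 140 °C, MeOH distilled off; then NaOMe (0.2 equiv), MeOH, 50 °C
Reagents that add atoms: none
Why: Ketal exchange and loss of methanol give enol ether 10 on the less hindered C9 side, and its Claisen rearrangement through the chair C10–C5–C6–O–C8–C9 forms C9–C10 on the ring-A face opposite the pseudoaxial C19 ester (sets C10), places H9 anti to C20 (sets C9, which is also the trans-2,5 ketone that methoxide equilibration secures) and leaves C5=C6 as an exocyclic methylene.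

Step 8
Reactants: 11 tert-butyl (1R,3S)-1,3-dimethyl-2-methylidene-3-[(1S,4R)-2-oxo-4-(prop-1-en-2-yl)cyclohexyl]cyclohexane-1-carboxylate
Product: 12 C8(OTf)=C14 enol triflate of 11
Conditions: KN(SiMe3)2, THF, −78 °C; PhNTf2, −78 → 0 °C
Reagents that add atoms: N-phenylbis(trifluoromethanesulfonimide), O=S(=O)(N(c1ccccc1)S(=O)(=O)C(F)(F)F)C(F)(F)F
Why: Kinetic deprotonation takes a C14 hydrogen because H9 is buried beside quaternary C10, so enol triflate formation is regioselective and C9 is locked from here on.

Step 9
Reactants: 12 C8(OTf)=C14 enol triflate of 11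
Product: 13 C8(CHO)=C14 enal
Conditions: Pd(PPh3)4 (5 mol %), LiCl (3 equiv), CO (3 atm), Bu3SnH (slow addition), THF, 50 °C
Reagents that add atoms: carbon monoxide, [C-]#[O+]
Why: Palladium-catalysed carbonylative reduction of a vinyl triflate (Stille-type formylation: oxidative addition, CO insertion, hydride transfer from tin) attaches C7 at the aldehyde level under neutral conditions that leave doubly allylic C13 untouched.

Step 10
Reactants: 13 C8(CHO)=C14 enal
Product: 15 saturated C7 aldehyde (formyl equatorial on C8; isopropenyl on C13; ring A on C9), via triethylsilyl enol ether 14 (not isolated)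
Conditions: Et3SiH, RhCl(PPh3)3 (2 mol %), toluene, 50 °C; then K2CO3 (0.2 equiv), MeOH, rt
Reagents that add atoms: none
Why: Rhodium-catalysed 1,4-hydrosilylation of an enal followed by methanolysis reduces only the conjugated double bond; C8 is epimerisable and settles equatorial, but its configuration is erased in step 13.

Step 11
Reactants: 15 saturated C7 aldehyde (formyl equatorial on C8; isopropenyl on C13; ring A on C9)
Product: 16 allylic alcohol (3-hydroxyprop-1-en-2-yl arm on C13)
Conditions: SeO2 (0.3 equiv), t-BuOOH (2 equiv), CH2Cl2, 0 °C → rt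
Reagents that add atoms: selenium dioxide (catalytic oxygen carrier), O=[Se]=O; tert-butyl hydroperoxide, CC(C)(C)OO
Why: Catalytic SeO2 allylic oxidation (ene reaction, then [2,3]-shift) hydroxylates the isopropenyl methyl group to create C15–O, while C5=C6 cannot react because both of its allylic carbons are quaternary.

Step 12
Reactants: 16 allylic alcohol (3-hydroxyprop-1-en-2-yl arm on C13)
Product: 17 allylic methyl carbonate (cyclisation precursor)
Conditions: ClCO2Me, pyridine, CH2Cl2, 0 °C
Reagents that add atoms: methyl chloroformate, COC(=O)Cl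
Why: O-acylation of the primary allylic alcohol gives a leaving group that supplies its own base (methoxide) on ionisation.

Step 13
Reactants: 17 allylic methyl carbonate (cyclisation precursor)
Product: 19 tert-butyl 7-oxo-6,7-seco-ent-kaura-5(6),16-dien-19-oate, via pyrrolidine enamine 18 (not isolated)
Conditions: Pd(PPh3)4 (8 mol %), pyrrolidine (40 mol %), THF (0.02 M), rt → 45 °C; aqueous NH4Cl work-up
Reagents that add atoms: none
Why: Pyrrolidine condenses with the C7 aldehyde to enamine 18 while zerovalent palladium ionises the carbonate (loss of CO2 and methoxide) to a 2-substituted π-allyl complex whose termini C15 and C17 are equivalent, C8 attacks one terminus on the side away from the metal, and hydrolysis of the iminium ion returns the amine. The closest known reaction type is the intramolecular Tsuji–Trost α-allylation of aldehydes under combined palladium and secondary-amine catalysis, which includes α-branched aldehydes that give quaternary carbons. Ring D (C8–C15–C16–C13–C14) closes in a 5-exo mode, with both the palladium–allyl bond that breaks and the surviving C16=C17 outside the new ring, and this completes the bicyclo[3.2.1]octane. C8 is the only new stereocentre and is fixed by the tether, since the arm reaches C8 only from the ring-C face it occupies on C13, which is also the face away from ring A on C9. Closure needs the trans-related C9 and C13 substituents both axial, and allylic 1,3-strain in the exocyclic enamine (nitrogen turned towards C14) already pushes the tertiary-alkyl group on C9 axial. The step needs C- over N-allylation: N-allylation is reversible under palladium whereas C-allylation gives an aldehyde without α-hydrogen, C7 is the only aldehyde present, and C5=C6 and the tert-butyl ester are inert.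

Step 14
Reactants: 19 tert-butyl 7-oxo-6,7-seco-ent-kaura-5(6),16-dien-19-oate
Product: 20 tert-butyl 16,17-dihydroxy-7-oxo-6,7-seco-ent-kaur-5(6)-en-19-oate (16-OH exo)
Conditions: OsO4 (2 mol %), NMO (1.1 equiv), acetone/H2O, 0 °C
Reagents that add atoms: N-methylmorpholine N-oxide, C[N+]1([O-])CCOCC1; water, O; osmium tetroxide (catalytic oxygen carrier), O=[Os](=O)(=O)=O
Why: Catalytic OsO4/NMO syn-dihydroxylation from the exo face of the bicyclo[3.2.1]octane (the side of the C14 bridge, away from C11 and C12) places 16-OH as in the target, while C5=C6 between two quaternary carbons should be too shielded to compete for one equivalent of oxidant.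

Step 15
Reactants: 20 tert-butyl 16,17-dihydroxy-7-oxo-6,7-seco-ent-kaur-5(6)-en-19-oate (16-OH exo)
Product: 21 16,17-acetonide of 20
Conditions: Me2C(OMe)2, PPTS (5 mol %), CH2Cl2, rt
Reagents that add atoms: 2,2-dimethoxypropane, COC(C)(C)OC
Why: Acetonide formation masks the C17 primary alcohol so that only C6 and C7 are oxidised in step 17.

Step 16
Reactants: 21 16,17-acetonide of 20
Product: 23 6,7-diol (C6 and C7 as CH2OH; H5 as in the target), via bis-borane adduct 22 (not isolated)
Conditions: BH3·THF (5 equiv), THF, 0 → 40 °C; then H2O2, pH 7 phosphate buffer, 0 °C → rt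
Reagents that add atoms: hydrogen peroxide, OO
Why: Brown hydroboration–oxidation, in which BH3 reduces the C7 aldehyde and adds to C5=C6 with boron on terminal C6 and hydrogen on C5 from the ring-A face opposite the axial C19 ester and C20 methyl (sets C5), and buffered peroxide avoids a free alkoxide that could close onto C19.

Step 17
Reactants: 23 6,7-diol (C6 and C7 as CH2OH; H5 as in the target)
Product: 24 6,7-dialdehyde (acetonide and tert-butyl ester retained)
Conditions: Dess–Martin periodinane (3 equiv), CH2Cl2, rt
Reagents that add atoms: none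
Why: Dess–Martin oxidation converts both primary alcohols to aldehydes under near-neutral conditions that should not epimerise C5.

Step 18
Reactants: 24 6,7-dialdehyde (acetonide and tert-butyl ester retained)
Product: 25 16,17-dihydroxy-6,7-dioxo-6,7-seco-ent-kauran-19-oic acid (target)
Conditions: CF3CO2H/CH2Cl2 1:4, H2O (10 equiv), 0 °C → rt
Reagents that add atoms: none
Why: One acidolysis removes both groups, the tert-butyl ester by alkyl–oxygen cleavage (insensitive to crowding at C19) and the acetonide by hydrolysis, and the adjacent C17 oxygen disfavours ionisation at C16.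

**Compound list**
1 | tert-butyl 2-oxocyclohexane-1-carboxylate | O=C1CCCCC1C(=O)OC(C)(C)C | starting material
2 | tert-butyl (1R)-1-methyl-2-oxocyclohexane-1-carboxylate | O=C1CCCC[C@@]1(C)C(=O)OC(C)(C)C | intermediate
3 | tert-butyl (1R)-1,3-dimethyl-2-oxocyclohexane-1-carboxylate (C3 epimers) | CC1CCC[C@@](C)(C(=O)OC(C)(C)C)C1=O | intermediate
4 | tert-butyl (1R)-1,3-dimethyl-2-(trifluoromethylsulfonyloxy)cyclohex-2-ene-1-carboxylate | CC1=C(OS(=O)(=O)C(F)(F)F)[C@](C)(C(=O)OC(C)(C)C)CCC1 | intermediate
5 | tert-butyl (1R)-2-(hydroxymethyl)-1,3-dimethylcyclohex-2-ene-1-carboxylate | CC1=C(CO)[C@](C)(C(=O)OC(C)(C)C)CCC1 | intermediate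
6 | cyclohex-2-en-1-one | O=C1C=CCCC1 | starting material
7 | 4,4,5,5-tetramethyl-2-(prop-1-en-2-yl)-1,3,2-dioxaborolane | CC(=C)B1OC(C)(C)C(C)(C)O1 | starting material
8 | (3R)-3-(prop-1-en-2-yl)cyclohexan-1-one | O=C1CCC[C@@H](C(C)=C)C1 | intermediate
9 | (3R)-1,1-dimethoxy-3-(prop-1-en-2-yl)cyclohexane | COC1(OC)CCC[C@@H](C(C)=C)C1 | intermediate
10 | allyl vinyl ether (C8 enol ether of ring C, double bond C8=C9, O-linked to C6 of 5) | CC1=C(COC2=CCC[C@@H](C(C)=C)C2)[C@](C)(C(=O)OC(C)(C)C)CCC1 | intermediate
11 | tert-butyl (1R,3S)-1,3-dimethyl-2-methylidene-3-[(1S,4R)-2-oxo-4-(prop-1-en-2-yl)cyclohexyl]cyclohexane-1-carboxylate | C[C@@]1([C@@H]2CC[C@@H](C(C)=C)CC2=O)CCC[C@@](C)(C(=O)OC(C)(C)C)C1=C | intermediate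
12 | C8(OTf)=C14 enol triflate of 11 | C[C@@]1([C@@H]2CC[C@@H](C(C)=C)C=C2OS(=O)(=O)C(F)(F)F)CCC[C@@](C)(C(=O)OC(C)(C)C)C1=C | intermediate
13 | C8(CHO)=C14 enal | C[C@@]1([C@@H]2CC[C@@H](C(C)=C)C=C2C=O)CCC[C@@](C)(C(=O)OC(C)(C)C)C1=C | intermediate
14 | (E)-triethylsilyl enol ether of the C7 aldehyde (C8=C7) | C[C@@]1([C@@H]2CC[C@@H](C(C)=C)C/C2=C\O[Si](CC)(CC)CC)CCC[C@@](C)(C(=O)OC(C)(C)C)C1=C | intermediate
15 | saturated C7 aldehyde (formyl equatorial on C8, trans to ring A on C9, cis to isopropenyl on C13) | C[C@@]1([C@@H]2CC[C@@H](C(C)=C)C[C@H]2C=O)CCC[C@@](C)(C(=O)OC(C)(C)C)C1=C | intermediate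
16 | allylic alcohol (3-hydroxyprop-1-en-2-yl arm on C13) | C[C@@]1([C@@H]2CC[C@@H](C(=C)CO)C[C@H]2C=O)CCC[C@@](C)(C(=O)OC(C)(C)C)C1=C | intermediate
17 | allylic methyl carbonate (cyclisation precursor) | C[C@@]1([C@@H]2CC[C@@H](C(=C)COC(=O)OC)C[C@H]2C=O)CCC[C@@](C)(C(=O)OC(C)(C)C)C1=C | intermediate
18 | pyrrolidine enamine of 17 (C8=C7, nitrogen towards C14) | C[C@@]1([C@@H]2CC[C@@H](C(=C)COC(=O)OC)C/C2=C\N3CCCC3)CCC[C@@](C)(C(=O)OC(C)(C)C)C1=C | intermediate
19 | tert-butyl 7-oxo-6,7-seco-ent-kaura-5(6),16-dien-19-oate | C[C@@]1([C@@H]2CC[C@@H]3C[C@@]2(C=O)CC3=C)CCC[C@@](C)(C(=O)OC(C)(C)C)C1=C | intermediate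
20 | tert-butyl 16,17-dihydroxy-7-oxo-6,7-seco-ent-kaur-5(6)-en-19-oate (16-OH exo) | C[C@@]1([C@@H]2CC[C@@H]3C[C@@]2(C=O)C[C@]3(O)CO)CCC[C@@](C)(C(=O)OC(C)(C)C)C1=C | intermediate
21 | 16,17-acetonide of 20 | C[C@@]1([C@@H]2CC[C@@H]3C[C@@]2(C=O)C[C@]3(OC4(C)C)CO4)CCC[C@@](C)(C(=O)OC(C)(C)C)C1=C | intermediate
22 | bis-borane adduct (C6–BH2, C7–O–BH2) | C[C@@]1([C@@H]2CC[C@@H]3C[C@@]2(COB)C[C@]3(OC4(C)C)CO4)CCC[C@@](C)(C(=O)OC(C)(C)C)[C@H]1CB | intermediate
23 | 6,7-diol (acetonide, tert-butyl ester) | C[C@@]1([C@@H]2CC[C@@H]3C[C@@]2(CO)C[C@]3(OC4(C)C)CO4)CCC[C@@](C)(C(=O)OC(C)(C)C)[C@H]1CO | intermediate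
24 | 6,7-dialdehyde (acetonide, tert-butyl ester) | C[C@@]1([C@@H]2CC[C@@H]3C[C@@]2(C=O)C[C@]3(OC4(C)C)CO4)CCC[C@@](C)(C(=O)OC(C)(C)C)[C@H]1C=O | intermediate
25 | 16,17-dihydroxy-6,7-dioxo-6,7-seco-ent-kauran-19-oic acid | C[C@@]1([C@@H]2CC[C@@H]3C[C@@]2(C=O)C[C@]3(O)CO)CCC[C@@](C)(C(=O)O)[C@H]1C=O | target

**Step count.** Total: 18 steps. Longest linear sequence: 16 steps (steps 1–4, then 7–18).

**Steps most likely to fail**

**Step 7.**
- What may go wrong: acid at 140 °C may ionise the tetrasubstituted allylic alcohol or strip isobutene from the ester. The shift may be slow because both termini are hindered. The facial bias at C10 may be modest, since methyl and ester on C4 differ only moderately in size.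
- Fallback (from 8 and 5, back to the route at 11): an anionic ester-enolate variant with no acid, a fixed reacting site and a much lower temperature. Ketone 8 is acylated at its less hindered α-carbon (C9) with NaH and dimethyl carbonate to methyl (4R)-2-oxo-4-(prop-1-en-2-yl)cyclohexane-1-carboxylate F1. DMAP-catalysed transesterification with 5 in toluene gives the ring-A allyl β-keto ester F2. Its dianion (LiN(iPr)2, 2.2 equiv, THF, −78 °C → rt) undergoes the Carroll rearrangement to the β-keto acid F3, which decarboxylates on warming in toluene and gives 11 after the same methoxide equilibration.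

**Step 13.**
- What may go wrong: enamine formation at the crowded α-branched aldehyde may be slow. Ring C may resist the diaxial conformer. The amine may be drained by N-allylation before C8 attacks.
- Fallback (from 17, back to the route at 19): an amine-free closure with a preformed nucleophile. Et3SiOTf and Et3N in CH2Cl2 convert 17 into the triethylsilyl enol ether carbonate F4. Pd2(dba)3·CHCl3 and dppe in THF at 65 °C ionise the carbonate, and the liberated methoxide desilylates the enol ether. The resulting aldehyde enolate is allylated at C8 within the π-allylpalladium ion pair, forming the same C8–C15 bond.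

**Step 16.**
- What may go wrong: hydroboration of an alkene flanked by two quaternary carbons may stall. The new C6 oxygen may close onto the C19 ester to a lactone.
- Fallback (from 21, back to the route at 24): a radical route through an epoxide that leaves C7 untouched. Dimethyldioxirane in acetone at 0 °C gives the 5,6-epoxide F5. Cp2TiCl (trivalent titanium, made from Cp2TiCl2 and Mn dust) with 1,4-cyclohexadiene in THF opens it reductively to the tertiary C5 radical. This radical takes a hydrogen atom on the face opposite C19 and C20 and gives the 6-hydroxy 7-aldehyde F6. A single Dess–Martin oxidation then gives 24.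

**Further compounds**
F1 | step 7 | methyl (4R)-2-oxo-4-(prop-1-en-2-yl)cyclohexane-1-carboxylate | COC(=O)C1CC[C@@H](C(C)=C)CC1=O
F2 | step 7 | ring-A allyl β-keto ester (ester of 5 with the acid of F1) | CC1=C(COC(=O)C2CC[C@@H](C(C)=C)CC2=O)[C@](C)(C(=O)OC(C)(C)C)CCC1
F3 | step 7 | β-keto acid from the Carroll shift (C9 carries CO2H and ring A; C9 configuration lost on decarboxylation) | C[C@@]1(C2(C(=O)O)CC[C@@H](C(C)=C)CC2=O)CCC[C@@](C)(C(=O)OC(C)(C)C)C1=C
F4 | step 13 | triethylsilyl enol ether carbonate derived from 17 | C[C@@]1([C@@H]2CC[C@@H](C(=C)COC(=O)OC)C/C2=C\O[Si](CC)(CC)CC)CCC[C@@](C)(C(=O)OC(C)(C)C)C1=C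
F5 | step 16 | 5,6-epoxide of 21 | C[C@@]1([C@@H]2CC[C@@H]3C[C@@]2(C=O)C[C@]3(OC4(C)C)CO4)CCC[C@@](C)(C(=O)OC(C)(C)C)[C@@]1(O5)C5
F6 | step 16 | 6-hydroxy 7-aldehyde (acetonide, tert-butyl ester) | C[C@@]1([C@@H]2CC[C@@H]3C[C@@]2(C=O)C[C@]3(OC4(C)C)CO4)CCC[C@@](C)(C(=O)OC(C)(C)C)[C@H]1CO
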